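**Retrosynthetic overview**
The route rests on ring B, the arene on the C3 arm: C3' carries a free OH beside OMe groups on C4' and C5'. This unsymmetrical 1,2,3-trioxygenation is not made by selective methylation but by building ring B last from a squarate C4 unit whose ketone carbon becomes C3'–OH.
Ring B is cut at C1'–C6' (Stille coupling of a 2-stannylallyl lactone with 4-chloro-2,3-dimethoxycyclobutenone) and at C2'–C3' (six-electron closure of the dienylketene formed by four-electron ring opening).
The stannane comes from (R)-β-(3,4-dimethoxybenzyl)-γ-butyrolactone by trans-selective alkylation with 2,3-dibromopropene and palladium-catalysed stannylation. The lactone comes from a Stobbe condensation, an asymmetric hydrogenation (sets C4) and a chemoselective ester reduction.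
Ring order: ring A is bought with 3,4-dimethoxybenzaldehyde; the lactone ring closes in step 3; the cyclobutenone comes from dimethyl squarate; ring B closes last, in step 8.

Key step: step 8

Assumption 1: in step 2 the (S,S) enantiomer of MOD-DIOP, (4S,5S)-4,5-bis{[bis(4-methoxy-3,5-dimethylphenyl)phosphino]methyl}-2,2-dimethyl-1,3-dioxolane, is taken to deliver the R acid 5; should the sense of induction be the opposite, the (R,R) ligand is used.
Assumption 2: chloride 15 is treated as too labile to store, so it is made cold and carried into step 8 at once without chromatography.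

Step 1
Reactants: 1 3,4-dimethoxybenzaldehyde; 2 dimethyl succinate
Product: 4 (E)-4-(3,4-dimethoxyphenyl)-3-(methoxycarbonyl)but-3-enoic acid, via paraconate lactone 3 (not isolated)
Conditions: NaOMe, MeOH, reflux; then aq. HCl
Reagents that add atoms: none
Why: Stobbe condensation, in which the succinate enolate adds to the aldehyde, the aldolate lactonises to 3 and base-induced E1cB opening gives the half-ester with the free acid on the methylene arm and the thermodynamically preferred E alkene (aryl trans to the ester).

Step 2
Reactants: 4 (E)-4-(3,4-dimethoxyphenyl)-3-(methoxycarbonyl)but-3-enoic acid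
Product: 5 (R)-4-(3,4-dimethoxyphenyl)-3-(methoxycarbonyl)butanoic acid
Conditions: H2 (5 atm), [Rh(cod)2]BF4 (0.5 mol%), (S,S)-MOD-DIOP (0.6 mol%), Et3N (1 equiv), MeOH, 30 °C; then aq. HCl
Reagents that add atoms: none
Why: Rhodium–bisphosphine asymmetric hydrogenation of an itaconate-type half-ester, in which carboxylate and alkene chelate the metal and the chiral ligand selects the alkene face, so that the stereocentre that becomes C4 of the lactone is set as R by the catalyst.

Step 3
Reactants: 5 (R)-4-(3,4-dimethoxyphenyl)-3-(methoxycarbonyl)butanoic acid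
Product: 7 (R)-4-(3,4-dimethoxybenzyl)dihydrofuran-2(3H)-one, via hydroxy acid 6 (not isolated)
Conditions: KOH (1 equiv), EtOH; CaCl2, NaBH4, EtOH, −10 °C to rt; then aq. HCl, rt
Reagents that add atoms: none
Why: Chemoselective ester reduction, since calcium borohydride reduces the methyl ester but not the potassium carboxylate, followed by acid-promoted lactonisation of 6 to the five-membered lactone; the stereocentre is not touched and is no longer alpha to a carbonyl group afterwards.

Step 4
Reactants: 7 (R)-4-(3,4-dimethoxybenzyl)dihydrofuran-2(3H)-one; 8 2,3-dibromopropene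
Product: 10 (3R,4R)-3-(2-bromoprop-2-en-1-yl)-4-(3,4-dimethoxybenzyl)dihydrofuran-2(3H)-one, via lithium enolate 9 (not isolated)
Conditions: LiHMDS, THF, −78 °C; then 8, DMPU, −78 to −40 °C
Reagents that add atoms: none
Why: Kinetic lactone enolate alkylation (SN2 at the allylic CH2Br of 8, the vinylic bromide being inert), in which the electrophile approaches the enolate face opposite the C4 benzyl group and so sets C3 as R in the trans relationship.

Step 5
Reactants: 10 (3R,4R)-3-(2-bromoprop-2-en-1-yl)-4-(3,4-dimethoxybenzyl)dihydrofuran-2(3H)-one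
Product: 11 (3R,4R)-4-(3,4-dimethoxybenzyl)-3-[2-(tributylstannyl)prop-2-en-1-yl]dihydrofuran-2(3H)-one
Conditions: (Bu3Sn)2 (1.5 equiv), Pd(PPh3)4 (5 mol%), toluene, 100 °C
Reagents that add atoms: hexabutylditin, CCCC[Sn](CCCC)(CCCC)[Sn](CCCC)(CCCC)CCCC
Why: Palladium-catalysed stannylation of an alkenyl bromide with a distannane (oxidative addition, Sn–Sn transmetalation, reductive elimination), in which the hindered 1,1-disubstituted alkenylstannane should couple back with remaining bromide only slowly and the neutral conditions leave the epimerisable trans lactone intact.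

Step 6
Reactants: 12 dimethyl squarate (3,4-dimethoxycyclobut-3-ene-1,2-dione)
Product: 13 4-hydroxy-2,3-dimethoxycyclobut-2-en-1-one (racemic)
Conditions: LiAlH(OtBu)3 (1.05 equiv), THF, −78 to −20 °C; pH 7 buffer
Reagents that add atoms: none
Why: Chemoselective 1,2-monoreduction, in which the bulky, mild hydride adds to one of the two equivalent carbonyl groups and the remaining carbonyl, now a vinylogous ester, is too deactivated to be reduced further at low temperature.

Step 7
Reactants: 13 4-hydroxy-2,3-dimethoxycyclobut-2-en-1-one
Product: 15 4-chloro-2,3-dimethoxycyclobut-2-en-1-one (racemic), via chlorosulfite 14 (not isolated)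
Conditions: SOCl2 (1.1 equiv), pyridine (1.2 equiv), CH2Cl2, −20 to 0 °C; cold filtration, used at once
Reagents that add atoms: thionyl chloride, O=S(Cl)Cl
Why: Deoxychlorination of an activated (allylic, alpha-keto) alcohol through chlorosulfite 14 with pyridine buffering the acid that would otherwise drive loss of methanol to the cyclobutenedione; an allylically transposed chloride would give the same oxocyclobutenyl palladium species in step 8, so positional fidelity of chlorine is not critical.

Step 8
Reactants: 11 (3R,4R)-4-(3,4-dimethoxybenzyl)-3-[2-(tributylstannyl)prop-2-en-1-yl]dihydrofuran-2(3H)-one; 15 4-chloro-2,3-dimethoxycyclobut-2-en-1-one (1.5 equiv)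
Product: 19 (3R,4R)-3-(3-hydroxy-4,5-dimethoxybenzyl)-4-(3,4-dimethoxybenzyl)dihydrofuran-2(3H)-one (the target), via alkenylcyclobutenone 16 (not isolated), via dienylketene 17 (not isolated), via cyclohexadienone 18 (not isolated)
Conditions: PdCl2(PhCN)2 (5 mol%), tri(2-furyl)phosphine (10 mol%), dioxane, 50 °C; then 100 °C
Reagents that add atoms: none
Why: Zerovalent palladium, formed in the flask from PdCl2(PhCN)2, inserts into the allylic C–Cl bond of 15, the alkenyl group is transferred from tin and reductive elimination at the CH terminus forms C1'–C6' in 16; at 100 °C 16 opens by a conrotatory four-electron process to dienylketene 17, whose ketene carbon bonds to the terminal methylene in a disrotatory six-electron electrocyclisation (C2'–C3') to give 18, and enolisation gives the phenol. The closest known reaction type is the Stille coupling of 4-chloro-2-cyclobutenones with alkenylstannanes followed by thermal benzannulation to phenols. Ring B is the only ring closed, and it closes by this six-electron electrocyclic mode from six sp2 carbons of 17. No stereocentre is formed, because the cyclobutenone CH of 16 becomes aromatic C6', and C3 and C4 of the lactone see only neutral conditions. The step needs bond formation at the chlorine-bearing CH terminus and not at the methoxy-bearing terminus of the oxocyclobutenyl palladium unit, which the lower substitution of that terminus and the retained vinylogous-ester conjugation should secure; the ring opening is reversible, so a ketene isomer with the alkenyl group turned outward drains through the isomer that can close. The atom mapping (ketone carbon to C3'–OH, methoxy carbons to C4' and C5', CH to C6', stannylated carbon to C1', methylene to C2') fixes the substitution pattern without any selective O-methylation.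

**Compound list**
1 | 3,4-dimethoxybenzaldehyde | COc1ccc(C=O)cc1OC | starting material
2 | dimethyl succinate | COC(=O)CCC(=O)OC | starting material
3 | methyl 2-(3,4-dimethoxyphenyl)-5-oxotetrahydrofuran-3-carboxylate (paraconate lactone, stereoisomer mixture, formed in the flask) | COC(=O)C1CC(=O)OC1c1ccc(OC)c(OC)c1 | intermediate
4 | (E)-4-(3,4-dimethoxyphenyl)-3-(methoxycarbonyl)but-3-enoic acid | COC(=O)/C(CC(=O)O)=C/c1ccc(OC)c(OC)c1 | intermediate
5 | (R)-4-(3,4-dimethoxyphenyl)-3-(methoxycarbonyl)butanoic acid | COC(=O)[C@H](Cc1ccc(OC)c(OC)c1)CC(=O)O | intermediate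
6 | (R)-4-(3,4-dimethoxyphenyl)-3-(hydroxymethyl)butanoic acid (formed in the flask) | OC[C@H](Cc1ccc(OC)c(OC)c1)CC(=O)O | intermediate
7 | (R)-4-(3,4-dimethoxybenzyl)dihydrofuran-2(3H)-one | COc1ccc(C[C@H]2COC(=O)C2)cc1OC | intermediate
8 | 2,3-dibromopropene | C=C(Br)CBr | starting material
9 | lithium enolate of 7, lithium (R)-3-(3,4-dimethoxybenzyl)-2,3-dihydrofuran-5-olate (formed in the flask) | COc1ccc(C[C@H]2COC([O-])=C2)cc1OC.[Li+] | intermediate
10 | (3R,4R)-3-(2-bromoprop-2-en-1-yl)-4-(3,4-dimethoxybenzyl)dihydrofuran-2(3H)-one | COc1ccc(C[C@H]2COC(=O)[C@@H]2CC(Br)=C)cc1OC | intermediate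
11 | (3R,4R)-4-(3,4-dimethoxybenzyl)-3-[2-(tributylstannyl)prop-2-en-1-yl]dihydrofuran-2(3H)-one | COc1ccc(C[C@H]2COC(=O)[C@@H]2CC(=C)[Sn](CCCC)(CCCC)CCCC)cc1OC | intermediate
12 | dimethyl squarate (3,4-dimethoxycyclobut-3-ene-1,2-dione) | COC1=C(OC)C(=O)C1=O | starting material
13 | 4-hydroxy-2,3-dimethoxycyclobut-2-en-1-one (racemic) | COC1=C(OC)C(O)C1=O | intermediate
14 | 2,3-dimethoxy-4-oxocyclobut-2-en-1-yl chlorosulfite (formed in the flask) | COC1=C(OC)C(OS(=O)Cl)C1=O | intermediate
15 | 4-chloro-2,3-dimethoxycyclobut-2-en-1-one (racemic) | COC1=C(OC)C(Cl)C1=O | intermediate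
16 | (3R,4R)-4-(3,4-dimethoxybenzyl)-3-[2-(2,3-dimethoxy-4-oxocyclobut-2-en-1-yl)prop-2-en-1-yl]dihydrofuran-2(3H)-one (both epimers at the cyclobutenone CH, formed in the flask) | COc1ccc(C[C@H]2COC(=O)[C@@H]2CC(=C)C2C(=O)C(OC)=C2OC)cc1OC | intermediate
17 | (3R,4R)-4-(3,4-dimethoxybenzyl)-3-[(3E)-4,5-dimethoxy-2-methylidene-6-oxohexa-3,5-dien-1-yl]dihydrofuran-2(3H)-one (dienylketene, formed in the flask) | COc1ccc(C[C@H]2COC(=O)[C@@H]2CC(=C)/C=C(OC)\C(OC)=C=O)cc1OC | intermediate
18 | (3R,4R)-4-(3,4-dimethoxybenzyl)-3-[(3,4-dimethoxy-5-oxocyclohexa-1,3-dien-1-yl)methyl]dihydrofuran-2(3H)-one (formed in the flask) | COc1ccc(C[C@H]2COC(=O)[C@@H]2CC2=CC(OC)=C(OC)C(=O)C2)cc1OC | intermediate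
19 | (3R,4R)-3-(3-hydroxy-4,5-dimethoxybenzyl)-4-(3,4-dimethoxybenzyl)dihydrofuran-2(3H)-one | COc1ccc(C[C@H]2COC(=O)[C@@H]2Cc2cc(O)c(OC)c(OC)c2)cc1OC | target

**Step count**
Total: 8 steps. Longest linear sequence: 6 steps (steps 1, 2, 3, 4, 5 and 8); steps 6 and 7 form the two-step side branch.

**Steps most likely to fail**

Step 8. The 1,1-disubstituted alkenyl group may transfer from tin too slowly, so that the oxocyclobutenyl palladium intermediate decomposes, or the new bond may form at the methoxy-bearing terminus and lead to a wrongly substituted arene. The fallback abandons the benzannulation; it sets out from lactone 7 and comes back to the route at target 19. Commercial 3-(benzyloxy)-4,5-dimethoxybenzaldehyde is reduced (NaBH4, MeOH, 0 °C) to [3-(benzyloxy)-4,5-dimethoxyphenyl]methanol F1 and brominated (PBr3, Et2O, 0 °C) to 1-(benzyloxy)-5-(bromomethyl)-2,3-dimethoxybenzene F2. Lithium enolate 9 (from 7, LiHMDS, THF, DMPU, −78 °C) is alkylated with F2 anti to the C4 benzyl group to give (3R,4R)-3-[3-(benzyloxy)-4,5-dimethoxybenzyl]-4-(3,4-dimethoxybenzyl)dihydrofuran-2(3H)-one F3. Hydrogenolysis (H2, Pd/C, EtOAc, rt) frees the C3' phenol and gives 19.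

Step 7. The chlorosulfite or the chloride may ionise, after which chloride attacks an O-methyl group; chloromethane is lost and the ring collapses to the cyclobutenedione. The fallback replaces the chloride by an ester leaving group with no nucleophilic counter-ion; it sets out from 13 and comes back to the route at alkenylcyclobutenone 16. Alcohol 13 is acetylated (Ac2O, pyridine, DMAP, CH2Cl2, 0 °C) to 2,3-dimethoxy-4-oxocyclobut-2-en-1-yl acetate F4, which should tolerate purification. F4 is coupled with stannane 11 under the conditions known for allylic acetates and alkenylstannanes (Pd(dba)2, LiCl, DMF, 40 °C) to give 16, which is then heated as in step 8.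

Step 5. The new stannane may be consumed by coupling with unreacted bromide 10, or may suffer protodestannylation at the temperature that oxidative addition requires. The fallback places tin by addition to an alkyne instead of substitution of a bromide; it sets out from lactone 7 and comes back to the route at alkenylcyclobutenone 16. Enolate 9 is alkylated with propargyl bromide (THF, DMPU, −78 °C), again trans to the C4 substituent, to give (3R,4R)-4-(3,4-dimethoxybenzyl)-3-(prop-2-yn-1-yl)dihydrofuran-2(3H)-one F5. Stannylcupration of the terminal alkyne with Me3SnCu·SMe2 in THF containing MeOH (−78 to −60 °C) puts tin on the internal carbon and gives (3R,4R)-4-(3,4-dimethoxybenzyl)-3-[2-(trimethylstannyl)prop-2-en-1-yl]dihydrofuran-2(3H)-one F6. F6 takes the place of 11 in step 8 and gives 16.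

**Further compounds**
F1 | step 8 | [3-(benzyloxy)-4,5-dimethoxyphenyl]methanol | COc1cc(CO)cc(OCc2ccccc2)c1OC
F2 | step 8 | 1-(benzyloxy)-5-(bromomethyl)-2,3-dimethoxybenzene | COc1cc(CBr)cc(OCc2ccccc2)c1OC
F3 | step 8 | (3R,4R)-3-[3-(benzyloxy)-4,5-dimethoxybenzyl]-4-(3,4-dimethoxybenzyl)dihydrofuran-2(3H)-one | COc1ccc(C[C@H]2COC(=O)[C@@H]2Cc2cc(OCc3ccccc3)c(OC)c(OC)c2)cc1OC
F4 | step 7 | 2,3-dimethoxy-4-oxocyclobut-2-en-1-yl acetate | COC1=C(OC)C(OC(C)=O)C1=O
F5 | step 5 | (3R,4R)-4-(3,4-dimethoxybenzyl)-3-(prop-2-yn-1-yl)dihydrofuran-2(3H)-one | COc1ccc(C[C@H]2COC(=O)[C@@H]2CC#C)cc1OC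
F6 | step 5 | (3R,4R)-4-(3,4-dimethoxybenzyl)-3-[2-(trimethylstannyl)prop-2-en-1-yl]dihydrofuran-2(3H)-one | COc1ccc(C[C@H]2COC(=O)[C@@H]2CC(=C)[Sn](C)(C)C)cc1OC
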